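North, at 0.43 mM of initiator, still shows 36.8 % free monomer at 10.0 min, more than the 21.2 % of east at 0.68 mM, yet north reads 98.9 % monomer in chains at 30.0 min. I want longer chains, so I plan to charge less initiator than either run and stop at the same time.

in all of them: free monomer 0.097 M
- north: initiator 0.43 mM; run made earlier
- east: initiator 0.68 mM; run made earlier
- flask: initiator 0.31 mM; time 30 min

- north (time / min: monomer in chains / %, free monomer / %): 2.00: 5.5, 94.6; 6.00: 34.6, 62.5; 10.0: 64.0, 36.8; 15.0: 81.8, 17.3; 25.0: 96.7, 4.5; 30.0: 98.9, 0
- east (time / min: monomer in chains / %, free monomer / %): 2.50: 11.8, 83.7; 4.00: 31.6, 67.9; 6.00: 50.6, 51.0; 10.0: 78.3, 21.2; 20.0: 96.6, 2.8; 30.0: 97.3, 0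

(scatter of a reading: 1 percentage point)

- the average divides the monomer in chains by the number of chains begun, living and dead together
- the numbers in the tables scatter by 1 percentage point (one standard deviation)
- the earlier runs do not show the number of chains; that part of a forecast is a guess

- average number of monomer units in a chain (chains begun, living or dead) at 30 min
- part of the free monomer that has reacted at 30 min

For this flask, [free monomer]/[initiator] at the charge is 313. I carry this charge ratio (the target degree of polymerisation); north has 226 and east 143. I assume each initiator used begins one chain, so in logarithms to base 10: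

lg dp = lg(charge ratio) + lg(share of monomer in chains) − lg(share of initiator used)

My own reckoning takes all the initiator as used and the forecast's 96.3 % as the share in chains:

lg dp = 2.50 + (−0.0164) = 2.48, so dp = 301

The forecast gives dp 320, higher than my figure, and c 96.3 %. Of its all-initiator figure it says: “Incomplete initiation would raise it.” Both figures stand above the charge ratio of north, so I charge the flask.

The flask gives dp 341 and c 96.0 %.

    free monomer + initiator → living end + monomer in chains (k = 0.0308 M⁻¹ s⁻¹)
    free monomer + living end → monomer in chains + living end, rate k2*[living end]*[free monomer] (k = 7.98 M⁻¹ s⁻¹)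
    monomer in chains → over-reaction product (k = 1.37 × 10⁻⁵ s⁻¹)

At 30.0 min the flask keeps 13.2 % of its initiator and holds 94.5 % monomer in chains, so:

lg dp = 2.53, so dp = 341

The neighbour flask with 0.39 M of free monomer has a charge ratio of 1260. At 30.0 min it keeps 0.310 % of its initiator and holds 96.7 % monomer in chains, so:

lg dp = 3.09, so dp = 1220

That neighbour flask gives dp 1220, with c at 98.5 %.

(The readings are calculated on assumed constants, and the scatter is random.)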